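I began with the gas.

| flask | substrate | gas phase | remark | time |
|---|---|---|---|---|
| zeta | 0.21 M | 16 mM (held) | the very flask that is asked about, followed so far |  |
| alpha | 0.10 M | 16 mM (held) | run made earlier |  |
| flask | 0.21 M | 16 mM (held) |  | 4.0 min |

| run | time / s | product / % | crystals / % |
|---|---|---|---|
| zeta | 10.0 | 7 | 1 |
| zeta | 12.0 | 9 | 0 |
| zeta | 20.0 | 12 | 0 |
| zeta | 30.0 | 14 | 1 |
| zeta | 50.0 | 26 | 0 |
| zeta | 80.0 | 38 | 5 |
| alpha | 10.0 | 13 | 0 |
| alpha | 12.0 | 13 | 0 |
| alpha | 20.0 | 18 | 1 |
| alpha | 25.0 | 22 | 0 |
| alpha | 40.0 | 31 | 0 |
| alpha | 60.0 | 49 | 0 |
| alpha | 90.0 | 60 | 0 |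

(scatter of a reading: 2 percentage points)
- what is said of product includes crystals
- crystals is a solid; its amount is given per volume of the solution
- at the start none of the gas is dissolved
- reactions considered so far: substrate + dissolved gas -> product; gas phase <-> dissolved gas; substrate <-> dormant form; crystals <-> product
- the product and crystals together standing at 4.0 min, as a percentage of the substrate charged
- concentration of dissolved gas in solution at 4.0 min, in percent of saturation

The zeta and alpha flasks looked nearly the same, but zeta held 2.10 times the substrate. After 10.0 s they had made 14.7 mM and 13.0 mM of product, a ratio of 1.13, less than the ratio of substrate. So I took the entry of gas as the rate-limiting step of that early stretch. The mean of the two readings, 1.39 mM s⁻¹, I called the gas ceiling, the product per second that entering gas can pay for. Zeta had made 79.8 mM by 80.0 s and alpha 60.0 mM by 90.0 s, yet over the larger charge zeta's amount was 38% of its charge and alpha's 60%.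

Over 4.0 min the ceiling came to 158% of the charge in the asked flask, more than that charge, so I reckoned the remainder instead. Zeta's last two readings showed a pace of 0.840 mM s⁻¹, below the ceiling. I assumed that this pace held until zeta's unconverted remainder, substrate and dormant form together, came down to alpha's at its last reading, 40.0 mM, which I put at 187 s. Between its last two readings alpha's remainder was falling by 0.00810 s⁻¹, and I assumed the same fall in the asked flask from then on, which left 26.1 mM unconverted. That gave me 87.6% converted. Setting gas entry equal to gas use gave dissolved gas at 84.7% of saturation.

The forecast said 88% and 74%, holding that “gas supply is largely limiting”. Its saturation lay below mine.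

The flask gave 88.9% and 78.3%, both within the forecast's margins. Gas passing into a solution kept empty could deliver 177% of the charge by then, and the flask's total was 56.3% of what my ceiling had offered.

    substrate + dissolved gas → product (k = 5.70 M⁻¹ s⁻¹)
    gas phase ⇌ dissolved gas, rate k2*(csat - [dissolved gas]) (kL = 0.0970 s⁻¹)
    substrate ⇌ dormant form (K = 2.50, k = 0.0690 s⁻¹)
    crystals ⇌ product, rate k4*(cs4 - [product]) while solid is left; crystals form when [product] > cs4 (solubility = 0.0720 M, k = 0.420 s⁻¹)

With 0.84 M of substrate, the ceiling pays for 39.7% of the charge by 4.0 min, less than that charge. That flask gave 40.4%.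

The readings are calculated with made-up constants, and the scatter is random.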